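**Counted in shares of its own charge, does the gamma run start faster than the theta run?**

all flasks: free catalyst 0.10 mM

| flask | starting material | remark | time |
|---|---|---|---|
| gamma | 0.20 M | the very flask that is asked about, followed so far |  |
| theta | 0.13 M | run made earlier |  |
| flask | 0.20 M |  | 6.0 h |

| run | time / min | target / % |
|---|---|---|
| gamma | 40.0 | 10 |
| gamma | 80.0 | 12 |
| gamma | 120 | 14 |
| gamma | 180 | 16 |
| gamma | 240 | 17 |
| gamma | 300 | 20 |
| theta | 2.50 | 0 |
| theta | 4.00 | 5 |
| theta | 6.00 | 2 |
| theta | 10.0 | 1 |
| theta | 15.0 | 3 |
| theta | 20.0 | 4 |
| theta | 30.0 | 6 |

(scatter of a reading: 1.5 percentage points)

- removed target is counted in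
- additions bring no volume worth counting

- larch: change nothing and wait 6.0 h more
- ash: at 6.0 h take out 90% of the target then present, then wait 6.0 h
- birch: at 6.0 h add free catalyst, 50.0% of the amount charged, then wait 6.0 h
- elm: at 6.0 h add starting material, 50.0% of the amount charged, then wait 6.0 h

- target, in percent of the starting material first charged, at 6.0 h
- the remedy with the largest gain of target, or "none" below 2 percentage points (larch / ash / birch / elm / none)
- target present, with what was taken out counted in, in percent of the starting material first charged, after ash
- target present, with what was taken out counted in, in percent of the starting material first charged, after elm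

Barely. Gamma is the flask itself, followed so far. Gamma's first reading, its time divided by its share of the charge, gives 400 min: this is the whole-charge time, the time a flask would need to turn its whole charge into target at that pace. Theta's last reading gives 500 min. Gamma's is shorter, but one scatter of 1.5 percentage points on the theta reading covers the gap. So, with free catalyst charged alike and as far as these two readings go, the start can be read as pseudo-first-order in c(starting material).

**And later in gamma?**

From 120 min to 300 min the same sum on gamma's readings gives 3000 min, which is 7.50 times the first value, as a reading with its scatter. Held for 6.0 h beyond 6.0 h, that pace is worth 12 points.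

**Would you commit to that, when target is the one thing you read?**

No. In gamma the time has been growing, and neither c(starting material) nor c(free catalyst) was measured. My rule is that the pace follows their product. The whole-charge time at any moment is then the starting value divided by both remaining shares, and it scales inversely with the catalyst charged. The readings don't give those shares.

The forecast reasons otherwise: “the slowing seems tied to product build-up”. It puts target at 21.5% (20% to 23.5%), picks ash, and gives 37% after ash (30% to 44%) and 32% after elm (27% to 38%).

The flask gives 19.0% at 6.0 h. The best remedy is ash, which reaches 32.1% and gains 13 points, more than any other remedy. Elm reaches 21.1%, less than the forecast's 32%.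

    starting material + free catalyst ⇌ target + free catalyst, rate k1*[starting material]*[free catalyst] forward; the back reaction follows from the equilibrium constant (K = 10.0, k = 0.884 L mol⁻¹ s⁻¹)
    target ⇌ isomer of the product A (K = 1.50, k = 0.00277 s⁻¹)
    isomer of the product A + free catalyst ⇌ isomer of the product B + free catalyst, rate k3*[free catalyst]*[isomer of the product A] forward; the back reaction follows from the equilibrium constant (K = 0.645, k = 26.5 L mol⁻¹ s⁻¹)
    isomer of the product B + free catalyst ⇌ starting material + free catalyst, rate k4*[free catalyst]*[isomer of the product B] forward; the back reaction follows from the equilibrium constant (k = 0.103 L mol⁻¹ s⁻¹)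
    target + free catalyst ⇌ isomer of the product C + free catalyst, rate k5*[free catalyst]*[target] forward; the back reaction follows from the equilibrium constant (K = 0.858, k = 3.98 L mol⁻¹ s⁻¹)
    free catalyst + target → spent catalyst A (k = 0.00155 L mol⁻¹ s⁻¹)
    free catalyst → spent catalyst B (k = 6.13 × 10⁻⁵ s⁻¹)

At 360 min the flask holds 19.6% starting material and 9.57% free catalyst, so by my rule the whole-charge time stands at 21400 min. Elm adds 50.0% of the charge, and the rule then gives 6010 min, worth 6 points at that held pace; the simulated gain is 2.1 points. For the neighbouring flask, charged with 4.0 × 10⁻⁵ M of free catalyst, the rule gives a start of 1000 min. With 47.2% starting material and 14.2% of its own free catalyst at 360 min, the rule gives 15000 min, shorter than the value for this flask, and that neighbouring flask holds 13.1% target.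

(The runs stem from a simulated flask with made-up constants; scatter was added.)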